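**Plan**
1. Retrosynthetic cuts, in order: the 1,10-epoxide oxygen; ring bond C3–C4 (alkenyl iodide + aldehyde); bond C7–C11 together with the C8–O bond, both traced back to a C7–C8 trans-oxirane; C5–C6 (alkyne + enal); C8–C9 (allyl–alkenyl coupling).
2. Forward: linear C3–C10 dienal → C6 alkynyl carbinol → anti-epoxy alcohol → five-membered lactone ring (first as a 2-methoxy-3-methylene-oxolane) by C7–C11 closure → lactone → Z-alkenyl iodide → ten-membered ring → epoxide.
3. Enabling feature: C7 lies between the oxygen-bearing C6 and C8, with O6 trans and O8 cis to C11 on the ring. This triad is the retron of an anti-2,3-epoxy alcohol, so opening the strained oxirane C7–C8 at C7 by a carbon tethered to O6 forms ring O6–C12–C11–C7–C6 and the C8 carbinol in one event.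
4. Helpers: C11 carries Br (handle for lithium) and C12 is held as a methyl acetal (lactol level) so that C11 is a σ-alkenyl anion rather than an enolate; Br leaves in step 9, the acetal in step 11.
5. Stereochemistry: C6 from catalytic asymmetric alkynylation; C7 and C8 from matched Sharpless epoxidation plus inversion at C7; C3 from CBS reduction; C1 and C10 from peripheral peracid attack on the macrocycle; 1(10)E from the Riley oxidation, 4Z from trans-hydrostannation.

Key step: step 9

Remark: germacrane numbering is used (ring C1–C10, lactone carbons C11–C13, C14 methyl, C15 hydroxymethyl); compounds 5, 8, 11 and 15 are taken as purchasable.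

**Step 1**
Reactants: 1 4-methylpent-3-en-1-ol
Product: 2 4-methoxybenzyl 4-methylpent-3-en-1-yl ether
Conditions: NaH, 4-methoxybenzyl chloride, Bu4NI (cat.), DMF, 0 °C to rt
Reagents that add atoms: 4-methoxybenzyl chloride, COc1ccc(CCl)cc1
Why: Williamson etherification of the primary alkoxide masks the future C3 oxygen as a PMB ether that lasts until step 15.

**Step 2**
Reactants: 2 4-methoxybenzyl 4-methylpent-3-en-1-yl ether
Product: 3 (E)-5-[(4-methoxybenzyl)oxy]-2-methylpent-2-en-1-ol
Conditions: SeO2 (cat.), t-BuOOH, salicylic acid (cat.), CH2Cl2, rt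
Reagents that add atoms: tert-butyl hydroperoxide, CC(C)(C)OO
Why: Riley allylic oxidation (ene reaction, then [2,3]-shift at selenium) hydroxylates the E-methyl group of the trisubstituted alkene, which fixes the 1(10)E geometry of the later ring.

**Step 3**
Reactants: 3 (E)-5-[(4-methoxybenzyl)oxy]-2-methylpent-2-en-1-ol
Product: 4 (E)-1-bromo-5-[(4-methoxybenzyl)oxy]-2-methylpent-2-ene
Conditions: CBr4, PPh3, CH2Cl2, 0 °C
Reagents that add atoms: carbon tetrabromide, BrC(Br)(Br)Br
Why: Appel bromination of a primary allylic alcohol proceeds by SN2 at carbon, without allylic shift or loss of alkene geometry.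

**Step 4**
Reactants: 4 (E)-1-bromo-5-[(4-methoxybenzyl)oxy]-2-methylpent-2-ene; 5 (E)-3-(tributylstannyl)prop-2-en-1-ol
Product: 6 (2E,5E)-8-[(4-methoxybenzyl)oxy]-5-methylocta-2,5-dien-1-ol
Conditions: Pd2(dba)3 (cat.), AsPh3, NMP, 40 °C
Reagents that add atoms: none
Why: Stille allyl–alkenyl coupling joins C8 to C9 at the primary allyl terminus with retention of both alkene geometries, giving the skipped diene.

**Step 5**
Reactants: 6 (2E,5E)-8-[(4-methoxybenzyl)oxy]-5-methylocta-2,5-dien-1-ol
Product: 7 (2E,5E)-8-[(4-methoxybenzyl)oxy]-5-methylocta-2,5-dienal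
Conditions: MnO2, CH2Cl2, rt
Reagents that add atoms: none
Why: MnO2 oxidises only the allylic alcohol, and its neutral conditions keep the skipped diene from moving into conjugation.

**Step 6**
Reactants: 7 (2E,5E)-8-[(4-methoxybenzyl)oxy]-5-methylocta-2,5-dienal; 8 tert-butyl(diphenyl)(prop-2-yn-1-yloxy)silane
Product: 9 (4S,5E,8E)-1-[(tert-butyldiphenylsilyl)oxy]-11-[(4-methoxybenzyl)oxy]-8-methylundeca-5,8-dien-2-yn-4-ol
Conditions: Me2Zn, (R,R)-ProPhenol (cat.), Ph3P=O (cat.), toluene, 4 °C
Reagents that add atoms: none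
Why: Zn-ProPhenol asymmetric alkynylation of an enal adds the zinc alkynylide 1,2 to one aldehyde face and sets C6 as S; the ligand enantiomer that gives this sense is to be confirmed on a model aldehyde, and the minor enantiomer is filtered out in step 7, which is fast only for the S carbinol.

**Step 7**
Reactants: 9 (4S,5E,8E)-enynol
Product: 10 (1R)-4-[(tert-butyldiphenylsilyl)oxy]-1-[(2R,3R)-3-{(2E)-5-[(4-methoxybenzyl)oxy]-2-methylpent-2-en-1-yl}oxiran-2-yl]but-2-yn-1-ol (anti-epoxy alcohol; C6 R, C7 R, C8 R)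
Conditions: Ti(OiPr)4, D-(−)-diisopropyl tartrate, t-BuOOH, 4 Å molecular sieves, CH2Cl2, −20 °C
Reagents that add atoms: tert-butyl hydroperoxide, CC(C)(C)OO
Why: Sharpless asymmetric epoxidation of a secondary E-allylic alcohol in the matched sense: with D-(−)-tartrate the peroxide oxygen is delivered to the face that gives the 7R,8R trans-oxirane anti (erythro) to the carbinol, and only the allylic alkene reacts while the isolated trisubstituted alkene and the alkyne are inert.

**Step 8**
Reactants: 10 anti-epoxy alcohol; 11 methoxyallene (1-methoxypropa-1,2-diene)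
Product: 12 O6-(2-bromo-1-methoxyprop-2-en-1-yl) mixed acetal of 10 (both epimers at acetal carbon C12)
Conditions: N-bromosuccinimide, CH2Cl2, −78 to −40 °C
Reagents that add atoms: N-bromosuccinimide, O=C1CCC(=O)N1Br
Why: Bromoacetalisation of an alkoxyallene (Ueno–Stork-type acetal formation): Br+ adds to the central allene carbon and O6 traps the methoxy-stabilised oxocarbenium ion; no base is present, so Payne rearrangement is avoided, and the electron-rich allene should outcompete the trisubstituted alkene for NBS at low temperature.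

**Step 9**
Reactants: 12 bromoallyl mixed acetal
Product: 14 (1R,3E)-1-[(2S,3R)-2-{3-[(tert-butyldiphenylsilyl)oxy]prop-1-yn-1-yl}-5-methoxy-4-methylideneoxolan-3-yl]-6-[(4-methoxybenzyl)oxy]-3-methylhex-3-en-1-ol (acetal epimers), via alkenyllithium 13 (not isolated)
Conditions: t-BuLi (2.1 equiv), Et2O/THF, −78 to −40 °C; then H2O
Reagents that add atoms: none
Why: Bromine–lithium exchange, which is faster than any deprotonation at −78 °C, turns C11–Br into an sp2 carbanion whose lone pair lies in the plane of the allyl acetal; this carbon attacks C7 of the trans-oxirane from the side opposite the C7–O bond, and relief of oxirane strain drives formation of the C7–C11 bond while the C8 oxygen leaves as its lithium alkoxide. The closest known reaction types are the Parham-type anionic cyclisation of aryl- and alkenyllithiums onto tethered epoxides and the use of 2-lithioacrolein acetals as acrolein α-anion equivalents. The new ring, the oxolane O6–C12–C11–C7–C6 that becomes the lactone, closes in the 5-exo-tet mode. C7 is set by stereospecific SN2 inversion of the oxirane carbon defined in step 7, C8 keeps the configuration of its C–O bond and C6 is untouched, so the anti-epoxy alcohol maps onto the trans-fused lactone (H6/H7 trans) with O8 cis to C11 on the future ten-membered ring; the acetal carbon is an inconsequential epimer mixture. The step needs attack at C7 and not at C8 (6-endo), which the three-atom O6–C12 tether and the collinear SN2 trajectory secure, and it needs a σ-carbanion and not an enolate, which is why C12 is held at the acetal level: a tethered ester enolate would face the disfavoured 5-(enolendo)-exo-tet geometry.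

**Step 10**
Reactants: 14 oxolane alcohol; 15 methacrylic anhydride
Product: 16 O8-methacrylate of 14
Conditions: DMAP (cat.), Et3N, CH2Cl2, 0 °C to rt
Reagents that add atoms: none
Why: DMAP-catalysed acylation of the only free hydroxyl installs the C8 ester of the target and protects O8 during the following oxidation.

**Step 11**
Reactants: 16 O8-methacrylate of 14
Product: 18 (1R,3E)-1-[(2S,3R)-2-{3-[(tert-butyldiphenylsilyl)oxy]prop-1-yn-1-yl}-4-methylidene-5-oxooxolan-3-yl]-6-[(4-methoxybenzyl)oxy]-3-methylhex-3-en-1-yl 2-methylprop-2-enoate, via lactol 17 (not isolated)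
Conditions: PPTS, acetone/H2O, 45 °C; then MnO2, CH2Cl2, rt
Reagents that add atoms: water, O
Why: Acid hydrolysis of the allylic mixed acetal gives the lactol, whose allylic hemiacetal is oxidised by MnO2 to the α-methylene-γ-lactone; this removes the acetal helper and leaves the silyl ether, the PMB ether and the methacrylate intact.

**Step 12**
Reactants: 18 silyl-protected alkynyl lactone
Product: 19 (1R,3E)-1-[(2S,3R)-2-(3-hydroxyprop-1-yn-1-yl)-4-methylidene-5-oxooxolan-3-yl]-6-[(4-methoxybenzyl)oxy]-3-methylhex-3-en-1-yl 2-methylprop-2-enoate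
Conditions: HF·pyridine, pyridine, THF, 0 °C to rt
Reagents that add atoms: none
Why: Buffered fluoride cleavage of the primary silyl ether spares the PMB ether, both esters and the Michael acceptors, and frees the propargylic hydroxyl needed as a directing group.

**Step 13**
Reactants: 19 propargylic alcohol
Product: 21 (1R,3E)-1-[(2S,3R)-2-[(1Z)-3-hydroxy-2-iodoprop-1-en-1-yl]-4-methylidene-5-oxooxolan-3-yl]-6-[(4-methoxybenzyl)oxy]-3-methylhex-3-en-1-yl 2-methylprop-2-enoate, via alkenylstannane 20 (not isolated)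
Conditions: [Cp*RuCl]4 (cat.), Bu3SnH, CH2Cl2, rt; then I2, CH2Cl2, 0 °C
Reagents that add atoms: iodine, II; tributyltin hydride, CCCC[SnH](CCCC)CCCC (its tin stays only in 20)
Why: Ruthenium-catalysed hydroxyl-directed trans-hydrostannation places tin on C4 (next to the free C15 hydroxyl) and hydrogen anti on C5, and iododestannylation with retention gives the Z-alkenyl iodide with iodine cis to C6, which fixes the 4Z geometry.

**Step 14**
Reactants: 21 Z-iodo allylic alcohol
Product: 22 O15-tert-butyldimethylsilyl ether of 21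
Conditions: TBSCl, imidazole, CH2Cl2, 0 °C
Reagents that add atoms: tert-butyldimethylsilyl chloride, CC(C)(C)[Si](C)(C)Cl
Why: Silylation of the primary allylic alcohol keeps O15 out of the two oxidations that follow.

**Step 15**
Reactants: 22 O15-silyl ether
Product: 23 primary alcohol at C3 (PMB removed)
Conditions: DDQ, CH2Cl2/pH 7 buffer, 0 °C
Reagents that add atoms: none
Why: Oxidative cleavage of the PMB ether by DDQ (hydride abstraction, hemiacetal hydrolysis) is orthogonal to the silyl ether, the alkenyl iodide and the esters.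

**Step 16**
Reactants: 23 primary alcohol
Product: 24 C3 aldehyde (β,γ-unsaturated), used at once
Conditions: Dess–Martin periodinane, NaHCO3, CH2Cl2, 0 °C
Reagents that add atoms: none
Why: Buffered Dess–Martin oxidation gives the aldehyde under conditions mild enough to keep the 1(10) alkene out of conjugation.

**Step 17**
Reactants: 24 iodo aldehyde
Product: 25 (1(10)E,4Z)-15-[(tert-butyldimethylsilyl)oxy]-3-hydroxy-8β-(methacryloyloxy)germacra-1(10),4,11(13)-trien-12,6α-olide (6R,7R,8R; both C3 epimers)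
Conditions: CrCl2, NiCl2 (cat.), DMSO/THF, rt, high dilution
Reagents that add atoms: none
Why: Intramolecular Nozaki–Hiyama–Kishi reaction: nickel-catalysed formation of the alkenylchromium reagent at C4 (alkene geometry retained) and its addition to the C3 aldehyde closes the ten-membered ring, and both C3 epimers are acceptable because steps 18 and 19 converge them.

**Step 18**
Reactants: 25 macrocyclic allylic alcohol
Product: 26 3-oxo macrocycle (cross-conjugated enone)
Conditions: Dess–Martin periodinane, NaHCO3, CH2Cl2, 0 °C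
Reagents that add atoms: none
Why: Dess–Martin oxidation of the allylic alcohol gives one enone from both epimers, erasing the uncontrolled C3 centre without touching the silyl ether or the esters.

**Step 19**
Reactants: 26 enone
Product: 27 (3S)-allylic alcohol, 15-O-silyl
Conditions: (R)-2-methyl-CBS-oxazaborolidine, catecholborane, toluene, −78 °C
Reagents that add atoms: none
Why: Corey–Bakshi–Shibata reduction: with the (R)-oxazaborolidine the alkenyl carbon C4 acts as the large substituent and the C2 methylene as the small one, so hydride delivery should give the 3S alcohol by reagent control, and 1,2-reduction at −78 °C spares the esters and alkenes.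

**Step 20**
Reactants: 27 (3S)-alcohol
Product: 28 (3S)-3,15-diol
Conditions: HF·pyridine, pyridine, THF, 0 °C
Reagents that add atoms: none
Why: Fluoride desilylation of the allylic primary silyl ether is done before the acid-sensitive epoxide exists.

**Step 21**
Reactants: 28 diol
Product: 29 target, (1R,3S,4Z,6R,7R,8R,10R)-1,10-epoxy-3,15-dihydroxy-8-(methacryloyloxy)germacra-4,11(13)-dien-12,6-olide
Conditions: 3-chloroperbenzoic acid, NaHCO3, CH2Cl2, −20 to 0 °C
Reagents that add atoms: 3-chloroperbenzoic acid, OOC(=O)c1cccc(Cl)c1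
Why: Prilezhaev epoxidation: the electron-rich 1(10) trisubstituted alkene should react ahead of the 4,5-alkene (deactivated by three allylic C–O bonds) and the two acrylate-type alkenes, and attack on the outer face of the E-alkene in the ring conformer with C14 on the β face should give the 1R,10R (1β,10α) epoxide.

**Compound list**
1 | 4-methylpent-3-en-1-ol | CC(C)=CCCO | starting material
2 | 4-methoxybenzyl 4-methylpent-3-en-1-yl ether | CC(C)=CCCOCc1ccc(OC)cc1 | intermediate
3 | (E)-5-[(4-methoxybenzyl)oxy]-2-methylpent-2-en-1-ol | OC/C(C)=C/CCOCc1ccc(OC)cc1 | intermediate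
4 | (E)-1-bromo-5-[(4-methoxybenzyl)oxy]-2-methylpent-2-ene | BrC/C(C)=C/CCOCc1ccc(OC)cc1 | intermediate
5 | (E)-3-(tributylstannyl)prop-2-en-1-ol | CCCC[Sn](CCCC)(CCCC)/C=C/CO | starting material
6 | (2E,5E)-8-[(4-methoxybenzyl)oxy]-5-methylocta-2,5-dien-1-ol | OC/C=C/C/C(C)=C/CCOCc1ccc(OC)cc1 | intermediate
7 | (2E,5E)-8-[(4-methoxybenzyl)oxy]-5-methylocta-2,5-dienal | O=C/C=C/C/C(C)=C/CCOCc1ccc(OC)cc1 | intermediate
8 | tert-butyl(diphenyl)(prop-2-yn-1-yloxy)silane | C#CCO[Si](c1ccccc1)(c1ccccc1)C(C)(C)C | starting material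
9 | (4S,5E,8E)-1-[(tert-butyldiphenylsilyl)oxy]-11-[(4-methoxybenzyl)oxy]-8-methylundeca-5,8-dien-2-yn-4-ol | CC(C)(C)[Si](c1ccccc1)(c1ccccc1)OCC#C[C@@H](O)/C=C/C/C(C)=C/CCOCc1ccc(OC)cc1 | intermediate
10 | (1R)-4-[(tert-butyldiphenylsilyl)oxy]-1-[(2R,3R)-3-{(2E)-5-[(4-methoxybenzyl)oxy]-2-methylpent-2-en-1-yl}oxiran-2-yl]but-2-yn-1-ol | CC(C)(C)[Si](c1ccccc1)(c1ccccc1)OCC#C[C@@H](O)[C@H]1O[C@@H]1C/C(C)=C/CCOCc1ccc(OC)cc1 | intermediate
11 | methoxyallene (1-methoxypropa-1,2-diene) | C=C=COC | starting material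
12 | O6-(2-bromo-1-methoxyprop-2-en-1-yl) mixed acetal of 10, acetal epimers | CC(C)(C)[Si](c1ccccc1)(c1ccccc1)OCC#C[C@@H](OC(OC)C(Br)=C)[C@H]1O[C@@H]1C/C(C)=C/CCOCc1ccc(OC)cc1 | intermediate
13 | 2-lithioallyl acetal (C11–Li) derived from 12, not isolated | CC(C)(C)[Si](c1ccccc1)(c1ccccc1)OCC#C[C@@H](OC(OC)C([Li])=C)[C@H]1O[C@@H]1C/C(C)=C/CCOCc1ccc(OC)cc1 | intermediate
14 | (1R,3E)-1-[(2S,3R)-2-{3-[(tert-butyldiphenylsilyl)oxy]prop-1-yn-1-yl}-5-methoxy-4-methylideneoxolan-3-yl]-6-[(4-methoxybenzyl)oxy]-3-methylhex-3-en-1-ol, acetal epimers | CC(C)(C)[Si](c1ccccc1)(c1ccccc1)OCC#C[C@H]1OC(OC)C(=C)[C@@H]1[C@H](O)C/C(C)=C/CCOCc1ccc(OC)cc1 | intermediate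
15 | methacrylic anhydride | C=C(C)C(=O)OC(=O)C(C)=C | starting material
16 | 2-methylprop-2-enoate (at O8) of 14 | CC(C)(C)[Si](c1ccccc1)(c1ccccc1)OCC#C[C@H]1OC(OC)C(=C)[C@@H]1[C@H](OC(=O)C(C)=C)C/C(C)=C/CCOCc1ccc(OC)cc1 | intermediate
17 | lactol (5-hydroxy-4-methylideneoxolane) from 16, not isolated | CC(C)(C)[Si](c1ccccc1)(c1ccccc1)OCC#C[C@H]1OC(O)C(=C)[C@@H]1[C@H](OC(=O)C(C)=C)C/C(C)=C/CCOCc1ccc(OC)cc1 | intermediate
18 | (1R,3E)-1-[(2S,3R)-2-{3-[(tert-butyldiphenylsilyl)oxy]prop-1-yn-1-yl}-4-methylidene-5-oxooxolan-3-yl]-6-[(4-methoxybenzyl)oxy]-3-methylhex-3-en-1-yl 2-methylprop-2-enoate | CC(C)(C)[Si](c1ccccc1)(c1ccccc1)OCC#C[C@H]1OC(=O)C(=C)[C@@H]1[C@H](OC(=O)C(C)=C)C/C(C)=C/CCOCc1ccc(OC)cc1 | intermediate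
19 | (1R,3E)-1-[(2S,3R)-2-(3-hydroxyprop-1-yn-1-yl)-4-methylidene-5-oxooxolan-3-yl]-6-[(4-methoxybenzyl)oxy]-3-methylhex-3-en-1-yl 2-methylprop-2-enoate | OCC#C[C@H]1OC(=O)C(=C)[C@@H]1[C@H](OC(=O)C(C)=C)C/C(C)=C/CCOCc1ccc(OC)cc1 | intermediate
20 | (Z)-alkenylstannane: analogue of 19 with a (1Z)-3-hydroxy-2-(tributylstannyl)prop-1-en-1-yl group on C6, not isolated | OC/C([Sn](CCCC)(CCCC)CCCC)=C/[C@H]1OC(=O)C(=C)[C@@H]1[C@H](OC(=O)C(C)=C)C/C(C)=C/CCOCc1ccc(OC)cc1 | intermediate
21 | (1R,3E)-1-[(2S,3R)-2-[(1Z)-3-hydroxy-2-iodoprop-1-en-1-yl]-4-methylidene-5-oxooxolan-3-yl]-6-[(4-methoxybenzyl)oxy]-3-methylhex-3-en-1-yl 2-methylprop-2-enoate | OC/C(I)=C/[C@H]1OC(=O)C(=C)[C@@H]1[C@H](OC(=O)C(C)=C)C/C(C)=C/CCOCc1ccc(OC)cc1 | intermediate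
22 | O15-tert-butyldimethylsilyl ether of 21 | CC(C)(C)[Si](C)(C)OC/C(I)=C/[C@H]1OC(=O)C(=C)[C@@H]1[C@H](OC(=O)C(C)=C)C/C(C)=C/CCOCc1ccc(OC)cc1 | intermediate
23 | primary alcohol at C3 from 22 (6-hydroxy-3-methylhex-3-enyl side chain) | CC(C)(C)[Si](C)(C)OC/C(I)=C/[C@H]1OC(=O)C(=C)[C@@H]1[C@H](OC(=O)C(C)=C)C/C(C)=C/CCO | intermediate
24 | C3 aldehyde from 23 (3-methyl-6-oxohex-3-enyl side chain) | CC(C)(C)[Si](C)(C)OC/C(I)=C/[C@H]1OC(=O)C(=C)[C@@H]1[C@H](OC(=O)C(C)=C)C/C(C)=C/CC=O | intermediate
25 | (1(10)E,4Z,6R,7R,8R)-15-[(tert-butyldimethylsilyl)oxy]-3-hydroxy-8-(methacryloyloxy)germacra-1(10),4,11(13)-trien-12,6-olide, C3 epimers | C=C(C)C(=O)O[C@@H]1C/C(C)=C/CC(O)/C(CO[Si](C)(C)C(C)(C)C)=C\[C@H]2OC(=O)C(=C)[C@@H]21 | intermediate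
26 | (1(10)E,4Z,6R,7R,8R)-15-[(tert-butyldimethylsilyl)oxy]-8-(methacryloyloxy)-3-oxogermacra-1(10),4,11(13)-trien-12,6-olide | C=C(C)C(=O)O[C@@H]1C/C(C)=C/CC(=O)/C(CO[Si](C)(C)C(C)(C)C)=C\[C@H]2OC(=O)C(=C)[C@@H]21 | intermediate
27 | (1(10)E,3S,4Z,6R,7R,8R)-15-[(tert-butyldimethylsilyl)oxy]-3-hydroxy-8-(methacryloyloxy)germacra-1(10),4,11(13)-trien-12,6-olide | C=C(C)C(=O)O[C@@H]1C/C(C)=C/C[C@H](O)/C(CO[Si](C)(C)C(C)(C)C)=C\[C@H]2OC(=O)C(=C)[C@@H]21 | intermediate
28 | (1(10)E,3S,4Z,6R,7R,8R)-3,15-dihydroxy-8-(methacryloyloxy)germacra-1(10),4,11(13)-trien-12,6-olide | C=C(C)C(=O)O[C@@H]1C/C(C)=C/C[C@H](O)/C(CO)=C\[C@H]2OC(=O)C(=C)[C@@H]21 | intermediate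
29 | (1R,3S,4Z,6R,7R,8R,10R)-1,10-epoxy-3,15-dihydroxy-8-(methacryloyloxy)germacra-4,11(13)-dien-12,6-olide | C=C(C)C(=O)O[C@@H]1C[C@@]2(C)O[C@@H]2C[C@H](O)/C(CO)=C\[C@H]2OC(=O)C(=C)[C@@H]21 | target

**Step count**
Total steps: 21. Longest linear sequence: 21 steps (1 to 29); 5, 8, 11 and 15 enter as purchased building blocks.

**Steps most likely to fail**

Step 9 (key ring closure). The alkenyllithium may be consumed before it reaches C7: by proton transfer from the propargylic C6–H, by β-elimination of alkoxide from the lithiated acetal, or by carbolithiation of the neighbouring alkyne; opening could also drift to the 6-endo mode at C8. Fallback (sets out from 10, returns at 18): the polar opening is replaced by a homolytic one. O-Propargylation of 10 (propargyl bromide, Ag2O, CH2Cl2) would give the propargyl ether F1. Cp2TiCl, made from Cp2TiCl2 and Zn dust in THF, would cleave the C7–O bond to a C7 radical that closes 5-exo-dig onto the ether alkyne (Nugent–RajanBabu-type radical cyclisation, trans ring substituents expected) to give the 4-methylideneoxolane alcohol F2. Acylation with 15 gives the methacrylate F3, and allylic oxidation of the ring CH2 next to oxygen (CrO3·3,5-dimethylpyrazole, CH2Cl2, −20 °C) gives lactone 18.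

Step 17 (ring closure to the ten-membered ring). Ring strain may favour intermolecular coupling over cyclisation, and the β,γ-unsaturated aldehyde may isomerise into conjugation before it reacts. Fallback (sets out from 20, returns at 26): the C3–C4 bond is made by acylation instead of carbonyl addition. The stannane 20 would be isolated and silylated (TBSCl, imidazole) to the silyl ether F4. DDQ frees the primary alcohol F5, Dess–Martin oxidation gives the aldehyde F6, and NaClO2/NaH2PO4/2-methyl-2-butene the carboxylic acid F7. 1-Chloro-N,N,2-trimethylprop-1-en-1-amine converts it into the acid chloride F8, which would be closed without isolation by intramolecular Stille acylation (Pd2(dba)3, tri(2-furyl)phosphine, toluene, high dilution) with retention of alkene geometry, giving enone 26 directly.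

Step 21 (late epoxidation). Hydroxyl-directed attack on the 4,5-alkene or poor facial selectivity at the 1(10) alkene would give regio- or stereoisomeric epoxides. Fallback (sets out from 27, returns at 29): reagent control one step earlier. Shi epoxidation of 27 with the D-fructose-derived ketone (Oxone, buffered MeCN/dimethoxymethane/water, 0 °C), whose spiro transition state should give the 1R,10R epoxide of an E-trisubstituted alkene, would give the silyl-protected epoxide F9; desilylation with Bu4NF buffered with AcOH (THF, 0 °C) gives 29.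

**Further compounds**
F1 | step 9 | O6-propargyl ether of 10 | CC(C)(C)[Si](c1ccccc1)(c1ccccc1)OCC#C[C@@H](OCC#C)[C@H]1O[C@@H]1C/C(C)=C/CCOCc1ccc(OC)cc1
F2 | step 9 | 4-methylideneoxolane alcohol (C12 as CH2; analogue of 14 without the methoxy group) | CC(C)(C)[Si](c1ccccc1)(c1ccccc1)OCC#C[C@H]1OCC(=C)[C@@H]1[C@H](O)C/C(C)=C/CCOCc1ccc(OC)cc1
F3 | step 9 | O8-methacrylate of F2 | CC(C)(C)[Si](c1ccccc1)(c1ccccc1)OCC#C[C@H]1OCC(=C)[C@@H]1[C@H](OC(=O)C(C)=C)C/C(C)=C/CCOCc1ccc(OC)cc1
F4 | step 17 | O15-tert-butyldimethylsilyl ether of stannane 20 | CC(C)(C)[Si](C)(C)OC/C([Sn](CCCC)(CCCC)CCCC)=C/[C@H]1OC(=O)C(=C)[C@@H]1[C@H](OC(=O)C(C)=C)C/C(C)=C/CCOCc1ccc(OC)cc1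
F5 | step 17 | primary alcohol at C3 from F4 | CC(C)(C)[Si](C)(C)OC/C([Sn](CCCC)(CCCC)CCCC)=C/[C@H]1OC(=O)C(=C)[C@@H]1[C@H](OC(=O)C(C)=C)C/C(C)=C/CCO
F6 | step 17 | C3 aldehyde from F5 | CC(C)(C)[Si](C)(C)OC/C([Sn](CCCC)(CCCC)CCCC)=C/[C@H]1OC(=O)C(=C)[C@@H]1[C@H](OC(=O)C(C)=C)C/C(C)=C/CC=O
F7 | step 17 | C3 carboxylic acid from F6 | CC(C)(C)[Si](C)(C)OC/C([Sn](CCCC)(CCCC)CCCC)=C/[C@H]1OC(=O)C(=C)[C@@H]1[C@H](OC(=O)C(C)=C)C/C(C)=C/CC(=O)O
F8 | step 17 | C3 acid chloride from F7 | CC(C)(C)[Si](C)(C)OC/C([Sn](CCCC)(CCCC)CCCC)=C/[C@H]1OC(=O)C(=C)[C@@H]1[C@H](OC(=O)C(C)=C)C/C(C)=C/CC(=O)Cl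
F9 | step 21 | 15-O-tert-butyldimethylsilyl ether of 29 (1R,10R epoxide) | C=C(C)C(=O)O[C@@H]1C[C@@]2(C)O[C@@H]2C[C@H](O)/C(CO[Si](C)(C)C(C)(C)C)=C\[C@H]2OC(=O)C(=C)[C@@H]21
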